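**Plan**

Flavonoid numbering is used for both halves. Unit 1 is the (2S)-flavanone and unit 2 the (2R,3R)-3-hydroxyflavanone, and they are joined C3'–C3'''.
Cuts, in order: the benzyl-type O-groups; C4–C4a of unit 2, which opens ring C to a (2R,3R)-3-aryl-3-aryloxy-2-hydroxypropanoic acid; the benzylic C2–O1 ether bond; the two C–O bonds at C2 and C3, leading back to an E-cinnamate; C2–C1' of unit 1; and the biaryl bond.
Enabling feature: ring A of unit 2 is a 1,3,5-trioxygenated benzene. The two carbons flanking C8a–O1 (later C4a and C8) are equivalent and strongly nucleophilic, and the para carbon (later C6) is out of reach, so the acyl carbon C4 can bond in only one way.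
Forward order: two different halves are cross-coupled to the biaryl. Rings A and C of unit 1 then arrive as a preformed chromone that accepts the biaryl boronic acid. The cinnamate arm is dihydroxylated and etherified with the ring A phenol, ring C of unit 2 closes last, and hydrogenolysis frees the target.
Stereochemistry: C2 of unit 1 comes from the rhodium/(S)-diphosphine catalyst. C3 of unit 2 comes from the (DHQ)2PHAL-controlled dihydroxylation. C2 of unit 2 comes from the same dihydroxylation followed by one SN2 inversion. The ring closure touches neither centre.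

Key step: step 12

Remark: the facial sense of the rhodium step is assigned by analogy with cyclic enones, where (S)-configured biaryl diphosphines give the spatial arrangement that corresponds to a (2S)-flavanone; both ligand antipodes are available.
Remark: the four numbered starting materials and all reagents are taken to be catalogue items.

Step 1
Reactants: 1 3-bromo-4-hydroxybenzaldehyde
Product: 2 tert-butyl (E)-3-(3-bromo-4-hydroxyphenyl)prop-2-enoate
Conditions: Ph3P=CHCO2t-Bu (1.5 equiv), toluene, 90 °C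
Reagents that add atoms: tert-butyl (triphenylphosphoranylidene)acetate CC(C)(C)OC(=O)C=P(c1ccccc1)(c1ccccc1)c1ccccc1
Why: Wittig olefination with an ester-stabilised ylide gives the E-enoate, tolerates the free phenol and the aryl bromide, and installs at the outset a tert-butyl ester that resists the aqueous bases of the next steps.

Step 2
Reactants: 2 tert-butyl (E)-3-(3-bromo-4-hydroxyphenyl)prop-2-enoate; 3 [2-(benzyloxy)-5-chlorophenyl]boronic acid
Product: 4 tert-butyl (E)-3-[2'-(benzyloxy)-5'-chloro-6-hydroxybiphenyl-3-yl]prop-2-enoate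
Conditions: Pd(PPh3)4 (5 mol %), aq Na2CO3, DME, 85 °C
Reagents that add atoms: none
Why: Suzuki–Miyaura coupling in which zerovalent palladium bearing PPh3 inserts into the C–Br bond (activated by the para acrylate) but not into the C–Cl bond of 3, so one step joins the two B rings, leaves one phenol free and the other benzylated, and keeps chloride as the handle for unit 1.

Step 3
Reactants: 4 tert-butyl (E)-3-[2'-(benzyloxy)-5'-chloro-6-hydroxybiphenyl-3-yl]prop-2-enoate
Product: 6 {6-(benzyloxy)-5'-[(E)-3-tert-butoxy-3-oxoprop-1-en-1-yl]-2'-hydroxybiphenyl-3-yl}boronic acid, via pinacol boronate 5 (not isolated)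
Conditions: B2pin2, Pd2(dba)3 (2 mol %), XPhos (8 mol %), KOAc, 1,4-dioxane, 100 °C; filter, concentrate; NaIO4, NH4OAc, acetone/H2O, rt
Reagents that add atoms: bis(pinacolato)diboron CC1(C)OB(OC1(C)C)B1OC(C)(C)C(C)(C)O1; water O
Why: Miyaura borylation of an electron-rich aryl chloride is known with the bulky XPhos ligand and the weak base KOAc, which spares phenol, enoate and ester, and periodate then destroys the pinacol released by hydrolysis to give the free boronic acid needed for fast transmetalation to rhodium, the phenol being shielded from oxidation by its conjugated ester.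

Step 4
Reactants: 7 2,4,6-trihydroxyacetophenone
Product: 8 1-[2,4-bis(benzyloxy)-6-hydroxyphenyl]ethanone
Conditions: BnBr (2.05 equiv), K2CO3, acetone, reflux
Reagents that add atoms: benzyl bromide BrCc1ccccc1
Why: Williamson etherification in which the hydroxyl group hydrogen-bonded to the acetyl oxygen is the least reactive, so two equivalents of benzyl bromide stop at the dibenzyl ether.

Step 5
Reactants: 8 1-[2,4-bis(benzyloxy)-6-hydroxyphenyl]ethanone
Product: 10 5,7-bis(benzyloxy)-4H-chromen-4-one, via enaminone 9 (not isolated)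
Conditions: Me2NCH(OMe)2, toluene, 100 °C; concentrate; conc. HCl, CH2Cl2, 40 °C
Reagents that add atoms: N,N-dimethylformamide dimethyl acetal COC(OC)N(C)C
Why: Enaminone route to chromones, in which the methyl ketone condenses with the amide acetal and acid then lets the ortho phenol add to the enaminone carbon and expel dimethylamine, closing ring C of unit 1 as a pyranone unsubstituted at C2 and C3.

Step 6
Reactants: 6 {6-(benzyloxy)-5'-[(E)-3-tert-butoxy-3-oxoprop-1-en-1-yl]-2'-hydroxybiphenyl-3-yl}boronic acid (1.5 equiv); 10 5,7-bis(benzyloxy)-4H-chromen-4-one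
Product: 11 tert-butyl (E)-3-{2'-(benzyloxy)-5'-[(2S)-5,7-bis(benzyloxy)-4-oxochroman-2-yl]-6-hydroxybiphenyl-3-yl}prop-2-enoate
Conditions: [Rh(OH)(cod)]2 (2.5 mol %), (S)-MeO-F12-BIPHEP [(S)-2,2'-bis[bis(3,4,5-trifluorophenyl)phosphino]-6,6'-dimethoxybiphenyl, 5.5 mol %], CH2Cl2/H2O, rt
Reagents that add atoms: none
Why: Hayashi–Miyaura asymmetric 1,4-addition, known for chromones including 5,7-dioxygenated ones, in which the aryl–rhodium species held by the (S)-diphosphine inserts C2=C3 of 10 from one face and water protonates the resulting rhodium enolate, setting C2 as S, while the base-free medium at room temperature prevents ring opening of the flavanone and leaves the donor-substituted β-aryl enoate of 6 untouched.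

Step 7
Reactants: 11 tert-butyl (E)-3-{2'-(benzyloxy)-5'-[(2S)-5,7-bis(benzyloxy)-4-oxochroman-2-yl]-6-hydroxybiphenyl-3-yl}prop-2-enoate
Product: 12 tert-butyl (E)-3-{2'-(benzyloxy)-6-[(benzyloxycarbonyl)oxy]-5'-[(2S)-5,7-bis(benzyloxy)-4-oxochroman-2-yl]biphenyl-3-yl}prop-2-enoate
Conditions: BnOCOCl (1.2 equiv), pyridine, CH2Cl2, 0 °C
Reagents that add atoms: benzyl chloroformate O=C(Cl)OCc1ccccc1
Why: O-acylation of the only free hydroxyl group with a chloroformate under pyridine, a base too weak to open the flavanone, turns the oxygen para to the future C2 of unit 2 from a donor into an acceptor and installs a group that the final hydrogenolysis removes.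

Step 8
Reactants: 12 tert-butyl (E)-3-{2'-(benzyloxy)-6-[(benzyloxycarbonyl)oxy]-5'-[(2S)-5,7-bis(benzyloxy)-4-oxochroman-2-yl]biphenyl-3-yl}prop-2-enoate
Product: 13 tert-butyl (2R,3S)-3-{2'-(benzyloxy)-6-[(benzyloxycarbonyl)oxy]-5'-[(2S)-5,7-bis(benzyloxy)-4-oxochroman-2-yl]biphenyl-3-yl}-2,3-dihydroxypropanoate
Conditions: K2OsO2(OH)4 (1 mol %), (DHQ)2PHAL (5 mol %), NMO (1.5 equiv), t-BuOH/THF/H2O, 0 °C to rt, slow addition of 12
Reagents that add atoms: N-methylmorpholine N-oxide C[N+]1([O-])CCOCC1; water O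
Why: Sharpless asymmetric dihydroxylation in which OsO4 bound to (DHQ)2PHAL adds both oxygens syn to the face of the E-cinnamate that gives the (2R,3S)-diol, the known outcome for cinnamates with this ligand, while NMO as reoxidant (also known for cinnamates) keeps the medium near neutral so that the aryl carbonate and the flavanone persist.

Step 9
Reactants: 14 phloroglucinol
Product: 15 3,5-bis(benzyloxy)phenol
Conditions: BnBr (2.0 equiv), K2CO3, DMF, rt
Reagents that add atoms: benzyl bromide BrCc1ccccc1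
Why: Williamson etherification under statistical control with two equivalents of benzyl bromide, the wanted diether being separated from the mono- and triethers by chromatography.

Step 10
Reactants: 13 tert-butyl (2R,3S)-3-{2'-(benzyloxy)-6-[(benzyloxycarbonyl)oxy]-5'-[(2S)-5,7-bis(benzyloxy)-4-oxochroman-2-yl]biphenyl-3-yl}-2,3-dihydroxypropanoate; 15 3,5-bis(benzyloxy)phenol (1.5 equiv)
Product: 16 tert-butyl (2R,3R)-3-{2'-(benzyloxy)-6-[(benzyloxycarbonyl)oxy]-5'-[(2S)-5,7-bis(benzyloxy)-4-oxochroman-2-yl]biphenyl-3-yl}-3-[3,5-bis(benzyloxy)phenoxy]-2-hydroxypropanoate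
Conditions: PPh3, DIAD (added last), toluene/THF, 0 °C to rt
Reagents that add atoms: none
Why: Mitsunobu etherification, in which the oxyphosphonium group of syn-2,3-dihydroxy esters is known to settle on the β-oxygen and the phenoxide of 15 displaces it at the benzylic carbon by SN2 with inversion (3S to 3R), the para carbonate disfavouring ionisation, so that the syn diol becomes the anti aryloxy alcohol while C2 is untouched.

Step 11
Reactants: 16 tert-butyl (2R,3R)-3-{2'-(benzyloxy)-6-[(benzyloxycarbonyl)oxy]-5'-[(2S)-5,7-bis(benzyloxy)-4-oxochroman-2-yl]biphenyl-3-yl}-3-[3,5-bis(benzyloxy)phenoxy]-2-hydroxypropanoate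
Product: 17 (2R,3R)-3-{2'-(benzyloxy)-6-[(benzyloxycarbonyl)oxy]-5'-[(2S)-5,7-bis(benzyloxy)-4-oxochroman-2-yl]biphenyl-3-yl}-3-[3,5-bis(benzyloxy)phenoxy]-2-hydroxypropanoic acid
Conditions: 85 % aq H3PO4, toluene/CH2Cl2, rt, vigorous stirring
Reagents that add atoms: none
Why: Acid-catalysed alkyl–oxygen cleavage of the tert-butyl ester with aqueous phosphoric acid, a reagent known to spare benzyl ethers and benzyloxycarbonyl groups, in which water captures the tert-butyl cation before it can alkylate the nucleophilic trioxygenated ring.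

Step 12
Reactants: 17 (2R,3R)-3-{2'-(benzyloxy)-6-[(benzyloxycarbonyl)oxy]-5'-[(2S)-5,7-bis(benzyloxy)-4-oxochroman-2-yl]biphenyl-3-yl}-3-[3,5-bis(benzyloxy)phenoxy]-2-hydroxypropanoic acid
Product: 20 (2R,3R)-5,7-bis(benzyloxy)-2-{2'-(benzyloxy)-6-[(benzyloxycarbonyl)oxy]-5'-[(2S)-5,7-bis(benzyloxy)-4-oxochroman-2-yl]biphenyl-3-yl}-3-hydroxychroman-4-one, via mixed trifluoroacetic anhydride 18 (not isolated), via 3-O-trifluoroacetate 19 (not isolated)
Conditions: (CF3CO)2O (3 equiv), CH2Cl2 (0.02 M), 0 °C to rt; evaporate; MeOH, rt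
Reagents that add atoms: none
Why: (CF3CO)2O first esterifies the C2 hydroxyl of the chain and converts the carboxyl group into the mixed anhydride 18, whose acyl carbon is attacked by the trioxygenated phenoxy ring at a carbon ortho to the ether oxygen, and loss of the arenium proton and of CF3CO2H gives ketone 19 (intramolecular Friedel–Crafts acylation, SEAr). The closest known reaction type is the cyclodehydration of 3-aryloxypropanoic acids to chroman-4-ones and of 3-aryl-3-aryloxypropanoic acids to flavanones with the same reagent. Ring C of unit 2 closes in the 6-exo-trig mode, the new bond being C4–C4a. No stereocentre is created: C2 and C3 were fixed in the open chain, neither is a reacting atom, no base is present that could enolise the anhydride, and the anti (2R,3R) chain maps onto the 2,3-trans ring, which is also the more stable diastereomer. Site selectivity is structural, because the two ortho carbons are equivalent, the para carbon cannot reach the acyl group and ring A of unit 1 is deactivated by its own carbonyl, while transfer of the wanted acyl group rather than CF3CO is secured by intramolecularity, dilution and only a small excess of anhydride. Ionisation of the benzylic C2–O1 bond and loss of CO are held back by the carbonate para to C2, by the electron-poor, non-participating trifluoroacetate at C3 and by the low temperature, and methanol then removes that labile ester without base.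

Step 13
Reactants: 20 (2R,3R)-5,7-bis(benzyloxy)-2-{2'-(benzyloxy)-6-[(benzyloxycarbonyl)oxy]-5'-[(2S)-5,7-bis(benzyloxy)-4-oxochroman-2-yl]biphenyl-3-yl}-3-hydroxychroman-4-one
Product: 21 (2R,3R)-2-{5'-[(2S)-5,7-dihydroxy-4-oxochroman-2-yl]-2',6-dihydroxybiphenyl-3-yl}-3,5,7-trihydroxychroman-4-one (CNP0201582.1)
Conditions: H2 (1 atm), 10 % Pd/C, THF/MeOH, rt
Reagents that add atoms: none
Why: Catalytic hydrogenolysis cleaves the five aryl benzyl ethers and the benzyl carbonate (which then loses CO2) under neutral conditions that leave both C2–O1 bonds, both ketones and all three stereocentres unchanged, as is usual for the last step of flavanone and dihydroflavonol syntheses.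

**Compound list**

1 | 3-bromo-4-hydroxybenzaldehyde | O=Cc1ccc(O)c(Br)c1 | starting material
2 | tert-butyl (E)-3-(3-bromo-4-hydroxyphenyl)prop-2-enoate | CC(C)(C)OC(=O)/C=C/c1ccc(O)c(Br)c1 | intermediate
3 | [2-(benzyloxy)-5-chlorophenyl]boronic acid | OB(O)c1cc(Cl)ccc1OCc1ccccc1 | starting material
4 | tert-butyl (E)-3-[2'-(benzyloxy)-5'-chloro-6-hydroxybiphenyl-3-yl]prop-2-enoate | CC(C)(C)OC(=O)/C=C/c1ccc(O)c(-c2cc(Cl)ccc2OCc2ccccc2)c1 | intermediate
5 | tert-butyl (E)-3-[2'-(benzyloxy)-6-hydroxy-5'-(4,4,5,5-tetramethyl-1,3,2-dioxaborolan-2-yl)biphenyl-3-yl]prop-2-enoate | CC(C)(C)OC(=O)/C=C/c1ccc(O)c(-c2cc(B3OC(C)(C)C(C)(C)O3)ccc2OCc2ccccc2)c1 | intermediate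
6 | {6-(benzyloxy)-5'-[(E)-3-tert-butoxy-3-oxoprop-1-en-1-yl]-2'-hydroxybiphenyl-3-yl}boronic acid | CC(C)(C)OC(=O)/C=C/c1ccc(O)c(-c2cc(B(O)O)ccc2OCc2ccccc2)c1 | intermediate
7 | 2,4,6-trihydroxyacetophenone | CC(=O)c1c(O)cc(O)cc1O | starting material
8 | 1-[2,4-bis(benzyloxy)-6-hydroxyphenyl]ethanone | CC(=O)c1c(O)cc(OCc2ccccc2)cc1OCc1ccccc1 | intermediate
9 | (E)-1-[2,4-bis(benzyloxy)-6-hydroxyphenyl]-3-(dimethylamino)prop-2-en-1-one | CN(C)/C=C/C(=O)c1c(O)cc(OCc2ccccc2)cc1OCc1ccccc1 | intermediate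
10 | 5,7-bis(benzyloxy)-4H-chromen-4-one | O=c1ccoc2cc(OCc3ccccc3)cc(OCc3ccccc3)c12 | intermediate
11 | tert-butyl (E)-3-{2'-(benzyloxy)-5'-[(2S)-5,7-bis(benzyloxy)-4-oxochroman-2-yl]-6-hydroxybiphenyl-3-yl}prop-2-enoate | O=C1C[C@@H](c2ccc(OCc3ccccc3)c(-c3cc(/C=C/C(=O)OC(C)(C)C)ccc3O)c2)Oc2cc(OCc3ccccc3)cc(OCc3ccccc3)c21 | intermediate
12 | tert-butyl (E)-3-{2'-(benzyloxy)-6-[(benzyloxycarbonyl)oxy]-5'-[(2S)-5,7-bis(benzyloxy)-4-oxochroman-2-yl]biphenyl-3-yl}prop-2-enoate | O=C1C[C@@H](c2ccc(OCc3ccccc3)c(-c3cc(/C=C/C(=O)OC(C)(C)C)ccc3OC(=O)OCc3ccccc3)c2)Oc2cc(OCc3ccccc3)cc(OCc3ccccc3)c21 | intermediate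
13 | tert-butyl (2R,3S)-3-{2'-(benzyloxy)-6-[(benzyloxycarbonyl)oxy]-5'-[(2S)-5,7-bis(benzyloxy)-4-oxochroman-2-yl]biphenyl-3-yl}-2,3-dihydroxypropanoate | O=C1C[C@@H](c2ccc(OCc3ccccc3)c(-c3cc([C@H](O)[C@@H](O)C(=O)OC(C)(C)C)ccc3OC(=O)OCc3ccccc3)c2)Oc2cc(OCc3ccccc3)cc(OCc3ccccc3)c21 | intermediate
14 | phloroglucinol | Oc1cc(O)cc(O)c1 | starting material
15 | 3,5-bis(benzyloxy)phenol | Oc1cc(OCc2ccccc2)cc(OCc2ccccc2)c1 | intermediate
16 | tert-butyl (2R,3R)-3-{2'-(benzyloxy)-6-[(benzyloxycarbonyl)oxy]-5'-[(2S)-5,7-bis(benzyloxy)-4-oxochroman-2-yl]biphenyl-3-yl}-3-[3,5-bis(benzyloxy)phenoxy]-2-hydroxypropanoate | O=C1C[C@@H](c2ccc(OCc3ccccc3)c(-c3cc([C@@H](Oc4cc(OCc5ccccc5)cc(OCc5ccccc5)c4)[C@@H](O)C(=O)OC(C)(C)C)ccc3OC(=O)OCc3ccccc3)c2)Oc2cc(OCc3ccccc3)cc(OCc3ccccc3)c21 | intermediate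
17 | (2R,3R)-3-{2'-(benzyloxy)-6-[(benzyloxycarbonyl)oxy]-5'-[(2S)-5,7-bis(benzyloxy)-4-oxochroman-2-yl]biphenyl-3-yl}-3-[3,5-bis(benzyloxy)phenoxy]-2-hydroxypropanoic acid | O=C1C[C@@H](c2ccc(OCc3ccccc3)c(-c3cc([C@@H](Oc4cc(OCc5ccccc5)cc(OCc5ccccc5)c4)[C@@H](O)C(=O)O)ccc3OC(=O)OCc3ccccc3)c2)Oc2cc(OCc3ccccc3)cc(OCc3ccccc3)c21 | intermediate
18 | mixed anhydride of trifluoroacetic acid with the (2R,3R)-2-(trifluoroacetoxy) derivative of acid 17 | O=C1C[C@@H](c2ccc(OCc3ccccc3)c(-c3cc([C@@H](Oc4cc(OCc5ccccc5)cc(OCc5ccccc5)c4)[C@@H](OC(=O)C(F)(F)F)C(=O)OC(=O)C(F)(F)F)ccc3OC(=O)OCc3ccccc3)c2)Oc2cc(OCc3ccccc3)cc(OCc3ccccc3)c21 | intermediate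
19 | 3-O-trifluoroacetate of 20, (2R,3R) in unit 2 and (2S) in unit 1 | O=C1C[C@@H](c2ccc(OCc3ccccc3)c(-c3cc([C@H]4Oc5cc(OCc6ccccc6)cc(OCc6ccccc6)c5C(=O)[C@@H]4OC(=O)C(F)(F)F)ccc3OC(=O)OCc3ccccc3)c2)Oc2cc(OCc3ccccc3)cc(OCc3ccccc3)c21 | intermediate
20 | (2R,3R)-5,7-bis(benzyloxy)-2-{2'-(benzyloxy)-6-[(benzyloxycarbonyl)oxy]-5'-[(2S)-5,7-bis(benzyloxy)-4-oxochroman-2-yl]biphenyl-3-yl}-3-hydroxychroman-4-one | O=C1C[C@@H](c2ccc(OCc3ccccc3)c(-c3cc([C@H]4Oc5cc(OCc6ccccc6)cc(OCc6ccccc6)c5C(=O)[C@@H]4O)ccc3OC(=O)OCc3ccccc3)c2)Oc2cc(OCc3ccccc3)cc(OCc3ccccc3)c21 | intermediate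
21 | (2R,3R)-2-{5'-[(2S)-5,7-dihydroxy-4-oxochroman-2-yl]-2',6-dihydroxybiphenyl-3-yl}-3,5,7-trihydroxychroman-4-one | O=C1C[C@@H](c2ccc(O)c(-c3cc([C@H]4Oc5cc(O)cc(O)c5C(=O)[C@@H]4O)ccc3O)c2)Oc2cc(O)cc(O)c21 | target

Total step count: 13. Longest linear sequence: 10 steps (1, 2, 3, 6, 7, 8, 10, 11, 12, 13).

**Steps most likely to fail**

Risk 1 (step 12). Several processes could compete with ring closure:
- transfer of the trifluoroacetyl group to the very electron-rich ring
- loss of CO from the activated α-oxygenated acid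
- acid-induced heterolysis of the benzylic ether, with erosion of the configuration at C2

The fallback sets out from 17 and divides the two tasks of the anhydride between separate reagents. Ac2O/pyridine (CH2Cl2, 0 °C, aqueous work-up) gives the 2-O-acetyl acid F1. 1-Chloro-N,N,2-trimethylprop-1-en-1-amine (CH2Cl2, 0 °C) converts it under neutral conditions into the acyl chloride F2. SnCl4 (CH2Cl2, −78 °C) then closes ring C by a classical Lewis acid Friedel–Crafts acylation. No second acyl donor is present in this step, and the neighbouring acetate can stabilise the acyl cation as an acetoxonium ion. The product is the 3-O-acetyl ketone F3. HCl in MeOH/CH2Cl2 (generated from AcCl, rt) removes the acetate, and the route is rejoined at 20.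

Risk 2 (step 10). Four things may go wrong:
- substitution at the C2 hydroxyl instead of the benzylic one
- cyclodehydration of the diol to a glycidate
- partial ionisation with incomplete inversion
- C-alkylation of the phenol

The fallback sets out from 13 and replaces innate regioselection by protecting-group control. TBSCl/imidazole (DMF, 0 °C) should silylate the more acidic hydroxyl next to the ester and give the 2-O-silyl ether F4. Only the benzylic hydroxyl is then left for the Mitsunobu reaction with 15 (PPh3, DIAD, toluene, 0 °C), which gives the silylated aryl ether F5. HF·pyridine (THF, 0 °C) frees the hydroxyl group, and the route is rejoined at 16.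

Risk 3 (step 6). Insertion into the hindered, electron-rich chromone may be slow enough for protodeboronation to win. The facial selectivity may be poor with this large aryl group. A second addition to the new ketone is also possible.

The fallback sets out from 6 and 10 and separates bond formation from stereocontrol. The more active, diphosphine-free [Rh(OH)(cod)]2 (dioxane/H2O, 40 °C) gives the racemic flavanone F6. Kinetic resolution by asymmetric transfer hydrogenation is a known way to enantiopure flavanones. With RuCl(p-cymene)[(R,R)-TsDPEN] and HCO2H/Et3N (EtOAc, rt) it should reduce the 2R ketone to the cis-(2R,4R)-flavan-4-ol F7. The 2S ketone is left unreduced and is separated by chromatography, and the route is rejoined at 11.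

**Further compounds**

F1 | step 12 | (2R,3R)-2-acetoxy derivative of acid 17 | O=C1C[C@@H](c2ccc(OCc3ccccc3)c(-c3cc([C@@H](Oc4cc(OCc5ccccc5)cc(OCc5ccccc5)c4)[C@@H](OC(C)=O)C(=O)O)ccc3OC(=O)OCc3ccccc3)c2)Oc2cc(OCc3ccccc3)cc(OCc3ccccc3)c21
F2 | step 12 | acyl chloride of F1, (2R,3R) | O=C1C[C@@H](c2ccc(OCc3ccccc3)c(-c3cc([C@@H](Oc4cc(OCc5ccccc5)cc(OCc5ccccc5)c4)[C@@H](OC(C)=O)C(=O)Cl)ccc3OC(=O)OCc3ccccc3)c2)Oc2cc(OCc3ccccc3)cc(OCc3ccccc3)c21
F3 | step 12 | 3-O-acetate of 20, (2R,3R) in unit 2 and (2S) in unit 1 | O=C1C[C@@H](c2ccc(OCc3ccccc3)c(-c3cc([C@H]4Oc5cc(OCc6ccccc6)cc(OCc6ccccc6)c5C(=O)[C@@H]4OC(C)=O)ccc3OC(=O)OCc3ccccc3)c2)Oc2cc(OCc3ccccc3)cc(OCc3ccccc3)c21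
F4 | step 10 | 2-O-(tert-butyldimethylsilyl) ether of diol 13, (2R,3S) | O=C1C[C@@H](c2ccc(OCc3ccccc3)c(-c3cc([C@H](O)[C@@H](O[Si](C)(C)C(C)(C)C)C(=O)OC(C)(C)C)ccc3OC(=O)OCc3ccccc3)c2)Oc2cc(OCc3ccccc3)cc(OCc3ccccc3)c21
F5 | step 10 | 2-O-(tert-butyldimethylsilyl) ether of 16, (2R,3R) | O=C1C[C@@H](c2ccc(OCc3ccccc3)c(-c3cc([C@@H](Oc4cc(OCc5ccccc5)cc(OCc5ccccc5)c4)[C@@H](O[Si](C)(C)C(C)(C)C)C(=O)OC(C)(C)C)ccc3OC(=O)OCc3ccccc3)c2)Oc2cc(OCc3ccccc3)cc(OCc3ccccc3)c21
F6 | step 6 | racemic form of 11 | O=C1CC(c2ccc(OCc3ccccc3)c(-c3cc(/C=C/C(=O)OC(C)(C)C)ccc3O)c2)Oc2cc(OCc3ccccc3)cc(OCc3ccccc3)c21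
F7 | step 6 | tert-butyl (E)-3-{2'-(benzyloxy)-5'-[(2R,4R)-5,7-bis(benzyloxy)-4-hydroxychroman-2-yl]-6-hydroxybiphenyl-3-yl}prop-2-enoate | O[C@@H]1C[C@H](c2ccc(OCc3ccccc3)c(-c3cc(/C=C/C(=O)OC(C)(C)C)ccc3O)c2)Oc2cc(OCc3ccccc3)cc(OCc3ccccc3)c21
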